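Cuts: the upper pyran (ring C) at O1–C2 and C3–C4, giving a ring A ortho-quinone methide and the ring B arylacetaldehyde; the lower pyran (ring E) at O1'–C8a' and C3'–C4'; ring D at D1–C(acyl) and D6–C(α), taken together as an aryne plus a ring A β-ketoester.
Enabling feature: ring D carries its two carbon substituents on neighbouring atoms, D1 (bonded to C4) and D6 (bonded to C3'), with the methoxy group on D2 next to D1 and the oxygen on D4 para to D1, so the D1–D6 edge can be an aryne triple bond polarised by the D2 methoxy group.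
Forward: an ortho-silylaryl triflate (from 5-bromovanillin) and the β-ketoester are joined by σ-insertion (no target ring forms), C3' is benzylated, ring E is closed by palladium-catalysed C–O coupling, the diaryl ketone is turned into the quinone methide that closes ring C, and lactol reduction and hydrogenolysis finish.
Stereochemistry: C3' (R) from (R)-4-benzyl-2-oxazolidinone in an enolate benzylation; C3 (R) from enamine catalysis by an (R)-diarylprolinol silyl ether; C4 (S) arises trans to C3 in the same annulation.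

Key step: step 8

Remark: ring A is the benzo ring of the upper chroman, ring B the aryl group on C3, ring D the central arene (D1 on C4, D2 OMe, D4 O, D6 on C3'), ring F the benzo ring of the lower chroman (primed numbers); the target is read as (3R,4S,3'R) with the aryl groups on C3 and C4 trans, and epimer mixtures at the benzhydrol carbinol carbon and at the lactol carbon are accepted because both centres are erased later; all five starting materials are taken as catalogue compounds.

Step 1
Reactants: 1 5-bromovanillin (3-bromo-4-hydroxy-5-methoxybenzaldehyde)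
Product: 2 3-bromo-5-methoxy-4-(methoxymethoxy)benzaldehyde
Conditions: MOMCl, i-Pr2NEt, CH2Cl2, 0 °C → rt
Reagents that add atoms: chloromethyl methyl ether, COCCl
Why: Williamson-type O-alkylation of the acidic phenol masks the oxygen that later becomes the triflate as an ether, which keeps the ring electron-rich enough for aryl migration in step 2.

Step 2
Reactants: 2 3-bromo-5-methoxy-4-(methoxymethoxy)benzaldehyde
Product: 4 3-bromo-5-methoxy-4-(methoxymethoxy)phenol, via aryl formate 3 (not isolated)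
Conditions: mCPBA, CH2Cl2, rt; then K2CO3 (0.2 equiv), MeOH, rt
Reagents that add atoms: 3-chloroperoxybenzoic acid, OOC(=O)c1cccc(Cl)c1
Why: Baeyer–Villiger (Dakin-type) oxidation of the alkoxy-substituted benzaldehyde should proceed with aryl migration to formate 3, whose methanolysis unveils the future D4 oxygen para to the MOM ether.

Step 3
Reactants: 4 3-bromo-5-methoxy-4-(methoxymethoxy)phenol
Product: 5 5-(benzyloxy)-1-bromo-3-methoxy-2-(methoxymethoxy)benzene
Conditions: BnBr, K2CO3, DMF, rt
Reagents that add atoms: benzyl bromide, BrCc1ccccc1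
Why: Williamson etherification of the only free phenol installs the benzyl group that stays on the D4 oxygen until the final hydrogenolysis.

Step 4
Reactants: 5 5-(benzyloxy)-1-bromo-3-methoxy-2-(methoxymethoxy)benzene
Product: 6 4-(benzyloxy)-2-bromo-6-methoxyphenol
Conditions: HCl (cat.), MeOH, 50 °C
Reagents that add atoms: none
Why: Acid-catalysed acetal cleavage removes the MOM group without touching the benzyl ether or the aryl bromide and frees the phenol flanked by bromine and methoxy.

Step 5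
Reactants: 6 4-(benzyloxy)-2-bromo-6-methoxyphenol
Product: 9 4-(benzyloxy)-2-methoxy-6-(trimethylsilyl)phenyl trifluoromethanesulfonate, via aryl trimethylsilyl ether 7 (not isolated), via lithium silylphenoxide 8 (not isolated)
Conditions: (Me3Si)2NH, THF, 65 °C, evaporate; n-BuLi, THF, −78 °C; Tf2O, −78 °C
Reagents that add atoms: hexamethyldisilazane, C[Si](C)(C)N[Si](C)(C)C; trifluoromethanesulfonic anhydride, O=S(=O)(OS(=O)(=O)C(F)(F)F)C(F)(F)F
Why: O-silylation followed by bromine–lithium exchange triggers a retro-Brook 1,3 O→C silyl shift to phenoxide 8, which is triflated on oxygen to give the ortho-silylaryl triflate with silicon exactly where bromine stood.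

Step 6
Reactants: 10 1-[4-(benzyloxy)-2-hydroxyphenyl]ethanone
Product: 11 1-[4-(benzyloxy)-2-(methoxymethoxy)phenyl]ethanone
Conditions: NaH, DMF, 0 °C; MOMCl, 0 °C → rt
Reagents that add atoms: chloromethyl methyl ether, COCCl
Why: Deprotonation of the chelated phenol and Williamson etherification with MOMCl block the phenol so that it cannot add to the aryne in step 8.

Step 7
Reactants: 11 1-[4-(benzyloxy)-2-(methoxymethoxy)phenyl]ethanone
Product: 12 methyl 3-[4-(benzyloxy)-2-(methoxymethoxy)phenyl]-3-oxopropanoate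
Conditions: NaH, (MeO)2CO, THF, reflux; then AcOH
Reagents that add atoms: dimethyl carbonate, COC(=O)OC
Why: Claisen condensation of the methyl ketone enolate with dimethyl carbonate is driven to completion by deprotonation of the β-ketoester formed.

Step 8
Reactants: 9 4-(benzyloxy)-2-methoxy-6-(trimethylsilyl)phenyl trifluoromethanesulfonate; 12 methyl 3-[4-(benzyloxy)-2-(methoxymethoxy)phenyl]-3-oxopropanoate
Product: 15 methyl 2-{5-(benzyloxy)-2-[4-(benzyloxy)-2-(methoxymethoxy)benzoyl]-3-methoxyphenyl}acetate, via 5-(benzyloxy)-3-methoxybenzyne 13 (not isolated), via caesium benzocyclobutenoxide 14 (not isolated)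
Conditions: CsF (2.5 equiv), MeCN, 80 °C
Reagents that add atoms: none
Why: Fluoride attack on silicon with loss of triflate releases aryne 13; the enolate carbon of 12 adds to the aryne carbon remote from the methoxy group (future D6), and the aryl anion left at D1 closes onto the ketone to give benzocyclobutenoxide 14, which fragments by C–C cleavage to the ortho-aroyl arylacetate, so that D6–C(α) and D1–C(acyl) form in one operation. The closest known reaction type is the acyl-alkylation of arynes by insertion into the C(acyl)–C(α) σ-bond of β-ketoesters. No ring of the target closes; the only ring formed is the transient four-membered carbocycle of 14 (4-exo-trig attack of the aryl anion on C=O), and it opens again. No stereocentre is created. The step needs regioselectivity only, and the D2 methoxy group secures it: its inductive pull and the distortion it imposes on the 3-alkoxyaryne make the distal carbon the electrophilic one, while the remote benzyloxy group cannot compete. The MOM ether on ring A keeps the ortho oxygen from O-arylation.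

Step 9
Reactants: 15 methyl 2-{5-(benzyloxy)-2-[4-(benzyloxy)-2-(methoxymethoxy)benzoyl]-3-methoxyphenyl}acetate
Product: 16 2-{5-(benzyloxy)-2-[4-(benzyloxy)-2-(methoxymethoxy)benzoyl]-3-methoxyphenyl}acetic acid
Conditions: LiOH, THF/MeOH/H2O, rt; then 1 M HCl to pH 3–4, 0 °C
Reagents that add atoms: lithium hydroxide, [Li+].[OH-]
Why: Saponification of the methyl ester leaves the non-enolisable diaryl ketone and the acetal untouched and gives the acid needed for attachment of the auxiliary.

Step 10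
Reactants: 16 2-{5-(benzyloxy)-2-[4-(benzyloxy)-2-(methoxymethoxy)benzoyl]-3-methoxyphenyl}acetic acid; 17 (R)-4-benzyl-2-oxazolidinone
Product: 19 (4R)-4-benzyl-3-(2-{5-(benzyloxy)-2-[4-(benzyloxy)-2-(methoxymethoxy)benzoyl]-3-methoxyphenyl}acetyl)-1,3-oxazolidin-2-one, via mixed pivalic anhydride 18 (not isolated)
Conditions: t-BuCOCl, Et3N, THF, −20 °C; then 17, LiCl, −20 °C → rt
Reagents that add atoms: none
Why: Activation as mixed anhydride 18 and LiCl/Et3N-mediated N-acylation is the standard route to Evans imides of arylacetic acids, and the low temperature should hold back ketene formation and cyclisation onto the neighbouring ketone.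

Step 11
Reactants: 20 2-bromo-4-hydroxybenzaldehyde
Product: 21 4-(benzyloxy)-2-bromobenzaldehyde
Conditions: BnBr, K2CO3, DMF, rt
Reagents that add atoms: benzyl bromide, BrCc1ccccc1
Why: Williamson etherification protects the future 7'-hydroxyl as the benzyl ether that is removed in the last step.

Step 12
Reactants: 21 4-(benzyloxy)-2-bromobenzaldehyde
Product: 22 [4-(benzyloxy)-2-bromophenyl]methanol
Conditions: NaBH4, MeOH, 0 °C
Reagents that add atoms: none
Why: Hydride reduction of the aldehyde gives the benzylic alcohol without touching the aryl bromide.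

Step 13
Reactants: 22 [4-(benzyloxy)-2-bromophenyl]methanol
Product: 23 4-(benzyloxy)-2-bromo-1-(bromomethyl)benzene
Conditions: PBr3, CH2Cl2, 0 °C
Reagents that add atoms: phosphorus tribromide, BrP(Br)Br
Why: PBr3 converts the benzylic alcohol into the bromide by SN2 displacement of a bromophosphite, and the ring bromine tempers the electron-rich benzyl bromide enough for isolation.

Step 14
Reactants: 19 (4R)-4-benzyl-3-(2-{5-(benzyloxy)-2-[4-(benzyloxy)-2-(methoxymethoxy)benzoyl]-3-methoxyphenyl}acetyl)-1,3-oxazolidin-2-one; 23 4-(benzyloxy)-2-bromo-1-(bromomethyl)benzene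
Product: 25 (4R)-4-benzyl-3-[(2R)-2-{5-(benzyloxy)-2-[4-(benzyloxy)-2-(methoxymethoxy)benzoyl]-3-methoxyphenyl}-3-[4-(benzyloxy)-2-bromophenyl]propanoyl]-1,3-oxazolidin-2-one, via sodium Z-enolate 24 (not isolated)
Conditions: NaN(SiMe3)2 (1.05 equiv), THF, −78 °C; then 23, −78 → −40 °C
Reagents that add atoms: none
Why: Evans asymmetric alkylation, in which the chelated Z-enolate 24 is benzylated on the face opposite the benzyl group of the (R)-auxiliary, which sets C3' as R (the aryl group outranks the new CH2Ar group, so the (R)-auxiliary gives the R descriptor here).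

Step 15
Reactants: 25 (4R)-4-benzyl-3-[(2R)-2-{5-(benzyloxy)-2-[4-(benzyloxy)-2-(methoxymethoxy)benzoyl]-3-methoxyphenyl}-3-[4-(benzyloxy)-2-bromophenyl]propanoyl]-1,3-oxazolidin-2-one
Product: 26 {4-(benzyloxy)-2-[(2R)-1-[4-(benzyloxy)-2-bromophenyl]-3-hydroxypropan-2-yl]-6-methoxyphenyl}[4-(benzyloxy)-2-(methoxymethoxy)phenyl]methanone
Conditions: LiBH4, H2O (1 equiv), Et2O, 0 °C
Reagents that add atoms: none
Why: Reductive cleavage of the N-acyl oxazolidinone by LiBH4 is fast at the exocyclic imide carbonyl, whereas the diaryl ketone, shielded by the 2,6-disubstituted ring D and deactivated by two alkoxy donors on ring A, should survive at 0 °C, and C3' should hold because the intermediate aldehyde is reduced as it forms.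

Step 16
Reactants: 26 {4-(benzyloxy)-2-[(2R)-1-[4-(benzyloxy)-2-bromophenyl]-3-hydroxypropan-2-yl]-6-methoxyphenyl}[4-(benzyloxy)-2-(methoxymethoxy)phenyl]methanone
Product: 27 {4-(benzyloxy)-2-[(3R)-7-(benzyloxy)chroman-3-yl]-6-methoxyphenyl}[4-(benzyloxy)-2-(methoxymethoxy)phenyl]methanone
Conditions: Pd(OAc)2 (5 mol%), 2-(di-tert-butylphosphino)-1,1'-binaphthyl (6 mol%), Cs2CO3, toluene, 70 °C
Reagents that add atoms: none
Why: Intramolecular Buchwald–Hartwig C–O coupling (oxidative addition of zerovalent palladium into the C–Br bond, alkoxide binding, reductive elimination) closes ring E as a six-membered ring, the bulky biaryl phosphine disfavouring β-hydride elimination, and C3' is not involved.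

Step 17
Reactants: 27 {4-(benzyloxy)-2-[(3R)-7-(benzyloxy)chroman-3-yl]-6-methoxyphenyl}[4-(benzyloxy)-2-(methoxymethoxy)phenyl]methanone
Product: 28 {4-(benzyloxy)-2-[(3R)-7-(benzyloxy)chroman-3-yl]-6-methoxyphenyl}[4-(benzyloxy)-2-hydroxyphenyl]methanone
Conditions: HCl (cat.), MeOH/THF, 50 °C
Reagents that add atoms: none
Why: Acidic methanolysis of the MOM acetal frees the ring A phenol at the ketone stage, where no acid-labile benzylic alcohol is yet present.

Step 18
Reactants: 28 {4-(benzyloxy)-2-[(3R)-7-(benzyloxy)chroman-3-yl]-6-methoxyphenyl}[4-(benzyloxy)-2-hydroxyphenyl]methanone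
Product: 29 5-(benzyloxy)-2-[{4-(benzyloxy)-2-[(3R)-7-(benzyloxy)chroman-3-yl]-6-methoxyphenyl}(hydroxy)methyl]phenol (both carbinol epimers)
Conditions: NaBH4 (excess), THF/MeOH, 0 °C → rt; neutral aqueous work-up; used crude
Reagents that add atoms: none
Why: Carbonyl reduction by NaBH4, assisted by the hydrogen bond from the ortho phenol, should give the ortho-hydroxybenzhydrol, whose carbinol configuration is irrelevant because this carbon becomes trigonal in step 23.

Step 19
Reactants: 30 2,6-dimethoxyphenol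
Product: 31 2-(benzyloxy)-1,3-dimethoxybenzene
Conditions: BnBr, K2CO3, DMF, rt
Reagents that add atoms: benzyl bromide, BrCc1ccccc1
Why: Williamson etherification protects the ring B hydroxyl as the benzyl ether removed in the last step.

Step 20
Reactants: 31 2-(benzyloxy)-1,3-dimethoxybenzene
Product: 32 3-(benzyloxy)-1-bromo-2,4-dimethoxybenzene
Conditions: NBS, MeCN, 0 °C → rt
Reagents that add atoms: N-bromosuccinimide, O=C1CCC(=O)N1Br
Why: Electrophilic aromatic bromination should occur para to a terminal methoxy group because the central benzyloxy group is twisted out of conjugation, as in 1,2,3-trimethoxybenzene.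

Step 21
Reactants: 32 3-(benzyloxy)-1-bromo-2,4-dimethoxybenzene
Product: 34 2-[3-(benzyloxy)-2,4-dimethoxyphenyl]ethanol, via aryllithium 33 (not isolated)
Conditions: n-BuLi, THF, −78 °C; ethylene oxide, −78 °C → rt; H2O
Reagents that add atoms: ethylene oxide, C1CO1
Why: Bromine–lithium exchange gives aryllithium 33, which opens the epoxide by SN2 attack to the 2-arylethanol.

Step 22
Reactants: 34 2-[3-(benzyloxy)-2,4-dimethoxyphenyl]ethanol
Product: 35 2-[3-(benzyloxy)-2,4-dimethoxyphenyl]acetaldehyde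
Conditions: Dess–Martin periodinane, CH2Cl2, 0 °C → rt; used at once
Reagents that add atoms: none
Why: Dess–Martin oxidation gives the arylacetaldehyde under near-neutral conditions without over-oxidation, and immediate use avoids its self-condensation.

Step 23
Reactants: 29 5-(benzyloxy)-2-[{4-(benzyloxy)-2-[(3R)-7-(benzyloxy)chroman-3-yl]-6-methoxyphenyl}(hydroxy)methyl]phenol; 35 2-[3-(benzyloxy)-2,4-dimethoxyphenyl]acetaldehyde
Product: 37 (3R,4S)-7-(benzyloxy)-3-[3-(benzyloxy)-2,4-dimethoxyphenyl]-4-{4-(benzyloxy)-2-[(3R)-7-(benzyloxy)chroman-3-yl]-6-methoxyphenyl}chroman-2-ol (both anomers), via ortho-quinone methide 36 (not isolated)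
Conditions: (R)-2-[diphenyl(trimethylsilyloxy)methyl]pyrrolidine (20 mol%), PhCO2H (20 mol%), CH2Cl2, rt
Reagents that add atoms: none
Why: Formal [4+2] annulation (enamine Michael addition, then hemiacetalisation) of quinone methide 36, released from 29 by acid-assisted loss of water, in which the E-enamine of 35 attacks through the face not shielded by the diphenyl(silyloxy)methyl group of the (R)-catalyst and so sets C3 as R, the trans transition state together with the thermodynamic preference of the epimerisable C3 places the ring D aryl group on C4 trans to ring B (4S), and the phenol then closes ring C as the six-membered lactol.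

Step 24
Reactants: 37 (3R,4S)-7-(benzyloxy)-3-[3-(benzyloxy)-2,4-dimethoxyphenyl]-4-{4-(benzyloxy)-2-[(3R)-7-(benzyloxy)chroman-3-yl]-6-methoxyphenyl}chroman-2-ol
Product: 38 (3R,4S)-7-(benzyloxy)-3-[3-(benzyloxy)-2,4-dimethoxyphenyl]-4-{4-(benzyloxy)-2-[(3R)-7-(benzyloxy)chroman-3-yl]-6-methoxyphenyl}chroman
Conditions: Et3SiH, CF3CO2H, CH2Cl2, −20 → 0 °C
Reagents that add atoms: none
Why: Ionic hydrogenation, in which acid ionises the lactol at C2 and Et3SiH delivers hydride there, turns C2 into the chroman methylene without touching C3 or C4.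

Step 25
Reactants: 38 (3R,4S)-7-(benzyloxy)-3-[3-(benzyloxy)-2,4-dimethoxyphenyl]-4-{4-(benzyloxy)-2-[(3R)-7-(benzyloxy)chroman-3-yl]-6-methoxyphenyl}chroman
Product: 39 (3R,4S)-3-(3-hydroxy-2,4-dimethoxyphenyl)-4-{4-hydroxy-2-[(3R)-7-hydroxychroman-3-yl]-6-methoxyphenyl}chroman-7-ol (CNP0305801.1)
Conditions: H2 (1 atm), 10% Pd/C, EtOAc/MeOH, rt
Reagents that add atoms: none
Why: Hydrogenolysis of the four benzyl aryl ethers over Pd/C should free the four phenols, while the chroman C–O bonds are alkyl aryl ethers and the three stereocentres carry no heteroatom, so nothing else is cleaved.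

Compound list
1 | 5-bromovanillin (3-bromo-4-hydroxy-5-methoxybenzaldehyde) | COc1cc(C=O)cc(Br)c1O | starting material
2 | 3-bromo-5-methoxy-4-(methoxymethoxy)benzaldehyde | COCOc1c(Br)cc(C=O)cc1OC | intermediate
3 | 3-bromo-5-methoxy-4-(methoxymethoxy)phenyl formate (not isolated) | COCOc1c(Br)cc(OC=O)cc1OC | intermediate
4 | 3-bromo-5-methoxy-4-(methoxymethoxy)phenol | COCOc1c(Br)cc(O)cc1OC | intermediate
5 | 5-(benzyloxy)-1-bromo-3-methoxy-2-(methoxymethoxy)benzene | COCOc1c(Br)cc(OCc2ccccc2)cc1OC | intermediate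
6 | 4-(benzyloxy)-2-bromo-6-methoxyphenol | COc1cc(OCc2ccccc2)cc(Br)c1O | intermediate
7 | [4-(benzyloxy)-2-bromo-6-methoxyphenoxy]trimethylsilane (not isolated) | COc1cc(OCc2ccccc2)cc(Br)c1O[Si](C)(C)C | intermediate
8 | lithium 4-(benzyloxy)-2-methoxy-6-(trimethylsilyl)phenoxide (not isolated) | [Li+].[O-]c1c(OC)cc(OCc2ccccc2)cc1[Si](C)(C)C | intermediate
9 | 4-(benzyloxy)-2-methoxy-6-(trimethylsilyl)phenyl trifluoromethanesulfonate | COc1cc(OCc2ccccc2)cc([Si](C)(C)C)c1OS(=O)(=O)C(F)(F)F | intermediate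
10 | 1-[4-(benzyloxy)-2-hydroxyphenyl]ethanone | CC(=O)c1ccc(OCc2ccccc2)cc1O | starting material
11 | 1-[4-(benzyloxy)-2-(methoxymethoxy)phenyl]ethanone | CC(=O)c1ccc(OCc2ccccc2)cc1OCOC | intermediate
12 | methyl 3-[4-(benzyloxy)-2-(methoxymethoxy)phenyl]-3-oxopropanoate | COC(=O)CC(=O)c1ccc(OCc2ccccc2)cc1OCOC | intermediate
13 | 5-(benzyloxy)-3-methoxybenzyne (5-(benzyloxy)-3-methoxy-1,2-didehydrobenzene, not isolated) | COC1=CC(OCc2ccccc2)=CC#C1 | intermediate
14 | caesium 4-(benzyloxy)-1-[4-(benzyloxy)-2-(methoxymethoxy)phenyl]-6-methoxy-2-(methoxycarbonyl)-1,2-dihydrocyclobutabenzen-1-olate (not isolated) | [Cs+].[O-]C1(c2ccc(OCc3ccccc3)cc2OCOC)C(C(=O)OC)c2cc(OCc3ccccc3)cc(OC)c21 | intermediate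
15 | methyl 2-{5-(benzyloxy)-2-[4-(benzyloxy)-2-(methoxymethoxy)benzoyl]-3-methoxyphenyl}acetate | COC(=O)Cc1cc(OCc2ccccc2)cc(OC)c1C(=O)c1ccc(OCc2ccccc2)cc1OCOC | intermediate
16 | 2-{5-(benzyloxy)-2-[4-(benzyloxy)-2-(methoxymethoxy)benzoyl]-3-methoxyphenyl}acetic acid | OC(=O)Cc1cc(OCc2ccccc2)cc(OC)c1C(=O)c1ccc(OCc2ccccc2)cc1OCOC | intermediate
17 | (R)-4-benzyl-2-oxazolidinone | O=C1N[C@H](Cc2ccccc2)CO1 | starting material
18 | 2-{5-(benzyloxy)-2-[4-(benzyloxy)-2-(methoxymethoxy)benzoyl]-3-methoxyphenyl}acetic pivalic anhydride (not isolated) | CC(C)(C)C(=O)OC(=O)Cc1cc(OCc2ccccc2)cc(OC)c1C(=O)c1ccc(OCc2ccccc2)cc1OCOC | intermediate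
19 | (4R)-4-benzyl-3-(2-{5-(benzyloxy)-2-[4-(benzyloxy)-2-(methoxymethoxy)benzoyl]-3-methoxyphenyl}acetyl)-1,3-oxazolidin-2-one | O=C1OC[C@@H](Cc2ccccc2)N1C(=O)Cc1cc(OCc2ccccc2)cc(OC)c1C(=O)c1ccc(OCc2ccccc2)cc1OCOC | intermediate
20 | 2-bromo-4-hydroxybenzaldehyde | O=Cc1ccc(O)cc1Br | starting material
21 | 4-(benzyloxy)-2-bromobenzaldehyde | O=Cc1ccc(OCc2ccccc2)cc1Br | intermediate
22 | [4-(benzyloxy)-2-bromophenyl]methanol | OCc1ccc(OCc2ccccc2)cc1Br | intermediate
23 | 4-(benzyloxy)-2-bromo-1-(bromomethyl)benzene | BrCc1ccc(OCc2ccccc2)cc1Br | intermediate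
24 | sodium (Z)-enolate of imide 19 (not isolated) | [Na+].[O-]/C(N1C(=O)OC[C@H]1Cc1ccccc1)=C\c1cc(OCc2ccccc2)cc(OC)c1C(=O)c1ccc(OCc2ccccc2)cc1OCOC | intermediate
25 | (4R)-4-benzyl-3-[(2R)-2-{5-(benzyloxy)-2-[4-(benzyloxy)-2-(methoxymethoxy)benzoyl]-3-methoxyphenyl}-3-[4-(benzyloxy)-2-bromophenyl]propanoyl]-1,3-oxazolidin-2-one | O=C1OC[C@@H](Cc2ccccc2)N1C(=O)[C@H](Cc1ccc(OCc2ccccc2)cc1Br)c1cc(OCc2ccccc2)cc(OC)c1C(=O)c1ccc(OCc2ccccc2)cc1OCOC | intermediate
26 | {4-(benzyloxy)-2-[(2R)-1-[4-(benzyloxy)-2-bromophenyl]-3-hydroxypropan-2-yl]-6-methoxyphenyl}[4-(benzyloxy)-2-(methoxymethoxy)phenyl]methanone | OC[C@H](Cc1ccc(OCc2ccccc2)cc1Br)c1cc(OCc2ccccc2)cc(OC)c1C(=O)c1ccc(OCc2ccccc2)cc1OCOC | intermediate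
27 | {4-(benzyloxy)-2-[(3R)-7-(benzyloxy)chroman-3-yl]-6-methoxyphenyl}[4-(benzyloxy)-2-(methoxymethoxy)phenyl]methanone | COCOc1cc(OCc2ccccc2)ccc1C(=O)c1c(OC)cc(OCc2ccccc2)cc1[C@@H]1COc2cc(OCc3ccccc3)ccc2C1 | intermediate
28 | {4-(benzyloxy)-2-[(3R)-7-(benzyloxy)chroman-3-yl]-6-methoxyphenyl}[4-(benzyloxy)-2-hydroxyphenyl]methanone | Oc1cc(OCc2ccccc2)ccc1C(=O)c1c(OC)cc(OCc2ccccc2)cc1[C@@H]1COc2cc(OCc3ccccc3)ccc2C1 | intermediate
29 | 5-(benzyloxy)-2-[{4-(benzyloxy)-2-[(3R)-7-(benzyloxy)chroman-3-yl]-6-methoxyphenyl}(hydroxy)methyl]phenol (both carbinol epimers) | Oc1cc(OCc2ccccc2)ccc1C(O)c1c(OC)cc(OCc2ccccc2)cc1[C@@H]1COc2cc(OCc3ccccc3)ccc2C1 | intermediate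
30 | 2,6-dimethoxyphenol | COc1cccc(OC)c1O | starting material
31 | 2-(benzyloxy)-1,3-dimethoxybenzene | COc1cccc(OC)c1OCc1ccccc1 | intermediate
32 | 3-(benzyloxy)-1-bromo-2,4-dimethoxybenzene | COc1ccc(Br)c(OC)c1OCc1ccccc1 | intermediate
33 | [3-(benzyloxy)-2,4-dimethoxyphenyl]lithium (not isolated) | [Li]c1ccc(OC)c(OCc2ccccc2)c1OC | intermediate
34 | 2-[3-(benzyloxy)-2,4-dimethoxyphenyl]ethanol | OCCc1ccc(OC)c(OCc2ccccc2)c1OC | intermediate
35 | 2-[3-(benzyloxy)-2,4-dimethoxyphenyl]acetaldehyde | O=CCc1ccc(OC)c(OCc2ccccc2)c1OC | intermediate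
36 | 3-(benzyloxy)-6-({4-(benzyloxy)-2-[(3R)-7-(benzyloxy)chroman-3-yl]-6-methoxyphenyl}methylidene)cyclohexa-2,4-dien-1-one (ortho-quinone methide, not isolated) | O=C1C=C(OCc2ccccc2)C=CC1=Cc1c(OC)cc(OCc2ccccc2)cc1[C@@H]1COc2cc(OCc3ccccc3)ccc2C1 | intermediate
37 | (3R,4S)-7-(benzyloxy)-3-[3-(benzyloxy)-2,4-dimethoxyphenyl]-4-{4-(benzyloxy)-2-[(3R)-7-(benzyloxy)chroman-3-yl]-6-methoxyphenyl}chroman-2-ol (both anomers) | COc1ccc([C@@H]2C(O)Oc3cc(OCc4ccccc4)ccc3[C@H]2c2c(OC)cc(OCc3ccccc3)cc2[C@@H]2COc3cc(OCc4ccccc4)ccc3C2)c(OC)c1OCc1ccccc1 | intermediate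
38 | (3R,4S)-7-(benzyloxy)-3-[3-(benzyloxy)-2,4-dimethoxyphenyl]-4-{4-(benzyloxy)-2-[(3R)-7-(benzyloxy)chroman-3-yl]-6-methoxyphenyl}chroman | COc1ccc([C@@H]2COc3cc(OCc4ccccc4)ccc3[C@H]2c2c(OC)cc(OCc3ccccc3)cc2[C@@H]2COc3cc(OCc4ccccc4)ccc3C2)c(OC)c1OCc1ccccc1 | intermediate
39 | (3R,4S)-3-(3-hydroxy-2,4-dimethoxyphenyl)-4-{4-hydroxy-2-[(3R)-7-hydroxychroman-3-yl]-6-methoxyphenyl}chroman-7-ol (CNP0305801.1) | COc1ccc([C@@H]2COc3cc(O)ccc3[C@H]2c2c(OC)cc(O)cc2[C@@H]2COc3cc(O)ccc3C2)c(OC)c1O | target

Total step count: 25. Longest linear sequence: 16 steps (steps 1–5, 8–10, 14–18 and 23–25, from 5-bromovanillin).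

Steps most likely to fail

1. Step 8. After the enolate has added to the aryne, the aryl anion at D1 may be protonated faster than it closes onto the ketone, which is crowded by the ortho MOM ether and deactivated by two alkoxy donors; plain α-arylation would then replace insertion. The fallback keeps the aryne and the disconnection but re-designs the acceptor; it sets out from 9 and comes back at 15. Commercial 2'-fluoro-4'-hydroxyacetophenone is benzylated (BnBr, K2CO3) to 1-[4-(benzyloxy)-2-fluorophenyl]ethanone F1 and condensed with dimethyl carbonate (NaH) to methyl 3-[4-(benzyloxy)-2-fluorophenyl]-3-oxopropanoate F2. Its ketone is flanked by a small fluorine that is no strong π-donor. Insertion of the aryne from 9 (CsF, MeCN, 80 °C) should pass through the fluoro-substituted caesium benzocyclobutenoxide F3 to methyl 2-{5-(benzyloxy)-2-[4-(benzyloxy)-2-fluorobenzoyl]-3-methoxyphenyl}acetate F4. The ketone-activated fluoride is then exchanged by SNAr with acetohydroxamic acid/K2CO3 in DMSO, a hydroxide surrogate. The O-aryl acetohydroxamate F5 collapses in the flask by Lossen-type fragmentation to methyl 2-{5-(benzyloxy)-2-[4-(benzyloxy)-2-hydroxybenzoyl]-3-methoxyphenyl}acetate F6, and MOM protection (MOMCl, i-Pr2NEt) gives 15.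

2. Step 23. Acid-assisted release of the quinone methide may be too slow or too unselective under the weak acid that the enamine cycle tolerates, so that self-condensation of the arylacetaldehyde takes over. The fallback separates quinone methide generation from the annulation; it sets out from 29 and comes back at 37. Treatment of 29 with p-toluenesulfinic acid in CH2Cl2 should give the crystalline sulfone 5-(benzyloxy)-2-[{4-(benzyloxy)-2-[(3R)-7-(benzyloxy)chroman-3-yl]-6-methoxyphenyl}(4-methylbenzenesulfonyl)methyl]phenol F7. Mild base (K2CO3) then eliminates sulfinate and releases 36 slowly in the presence of 35 and the same (R)-prolinol silyl ether, a known base-triggered mode for enamine additions to ortho-quinone methides.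

3. Step 15. Hydride attack on the diaryl ketone may compete with cleavage of the imide and give mixtures of ketone and carbinol. The fallback drops the chemoselectivity requirement; it sets out from 25 and comes back at 26. LiAlH4 (THF, 0 °C) reduces imide and ketone together to the diol {4-(benzyloxy)-2-[(2R)-1-[4-(benzyloxy)-2-bromophenyl]-3-hydroxypropan-2-yl]-6-methoxyphenyl}[4-(benzyloxy)-2-(methoxymethoxy)phenyl]methanol F8. MnO2 (CH2Cl2, rt) then re-oxidises only the diaryl carbinol and leaves the primary alcohol, which gives 26.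

Further compounds
F1 | step 8 | 1-[4-(benzyloxy)-2-fluorophenyl]ethanone | CC(=O)c1ccc(OCc2ccccc2)cc1F
F2 | step 8 | methyl 3-[4-(benzyloxy)-2-fluorophenyl]-3-oxopropanoate | COC(=O)CC(=O)c1ccc(OCc2ccccc2)cc1F
F3 | step 8 | caesium 4-(benzyloxy)-1-[4-(benzyloxy)-2-fluorophenyl]-6-methoxy-2-(methoxycarbonyl)-1,2-dihydrocyclobutabenzen-1-olate | [Cs+].[O-]C1(c2ccc(OCc3ccccc3)cc2F)C(C(=O)OC)c2cc(OCc3ccccc3)cc(OC)c21
F4 | step 8 | methyl 2-{5-(benzyloxy)-2-[4-(benzyloxy)-2-fluorobenzoyl]-3-methoxyphenyl}acetate | COC(=O)Cc1cc(OCc2ccccc2)cc(OC)c1C(=O)c1ccc(OCc2ccccc2)cc1F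
F5 | step 8 | methyl 2-{2-[2-(acetamidooxy)-4-(benzyloxy)benzoyl]-5-(benzyloxy)-3-methoxyphenyl}acetate | COC(=O)Cc1cc(OCc2ccccc2)cc(OC)c1C(=O)c1ccc(OCc2ccccc2)cc1ONC(C)=O
F6 | step 8 | methyl 2-{5-(benzyloxy)-2-[4-(benzyloxy)-2-hydroxybenzoyl]-3-methoxyphenyl}acetate | COC(=O)Cc1cc(OCc2ccccc2)cc(OC)c1C(=O)c1ccc(OCc2ccccc2)cc1O
F7 | step 23 | 5-(benzyloxy)-2-[{4-(benzyloxy)-2-[(3R)-7-(benzyloxy)chroman-3-yl]-6-methoxyphenyl}(4-methylbenzenesulfonyl)methyl]phenol | Cc1ccc(cc1)S(=O)(=O)C(c1ccc(OCc2ccccc2)cc1O)c1c(OC)cc(OCc2ccccc2)cc1[C@@H]1COc2cc(OCc3ccccc3)ccc2C1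
F8 | step 15 | {4-(benzyloxy)-2-[(2R)-1-[4-(benzyloxy)-2-bromophenyl]-3-hydroxypropan-2-yl]-6-methoxyphenyl}[4-(benzyloxy)-2-(methoxymethoxy)phenyl]methanol | OC[C@H](Cc1ccc(OCc2ccccc2)cc1Br)c1cc(OCc2ccccc2)cc(OC)c1C(O)c1ccc(OCc2ccccc2)cc1OCOC
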